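## Retrosynthetic overview

1. Target ⇐ C9 hydroxylation (enolate + oxaziridine) of the C3 ester; ester ⇐ 3α-alcohol + the (Z,Z)-acid, itself made from 3-methylfuran-2(5H)-one and angelic anhydride.
2. trans-Decalin alcohol ⇐ Li/NH3 reduction of 3α-hydroxyeremophila-7(11),9-dien-8-one.
3. That dienone ⇐ 3α,4α-epoxyeudesm-7(11)-en-8-one by an epoxide-triggered 1,2-H / 1,2-CH3 shift cascade (eudesmane → eremophilane, as in the biosynthesis).
4. Epoxide ⇐ eudesma-3,7(11)-dien-8-one ⇐ germacrone by enantioselective proton-initiated transannular cyclisation.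
5. Ring order: the ten-membered ring is bought; ring A and ring B form together through the C5–C10 bond in step 1; no ring is formed afterwards.

The enantiomer of the chiral acid that gives the (5R,10R) series is used in step 1.

Numbering is eudesmane/eremophilane numbering (ring A = C1–C5, C10; ring B = C5–C10). The target is 3α-acyloxy, 4β-CH3, 5β-CH3, 9α-OH, 10α-H, i.e. (3R,4R,5R,9S,10R).

## Route

Step 1
Reactants: 1 germacrone
Product: 2 (5R,10R)-eudesma-3,7(11)-dien-8-one
Conditions: 2'-[(2-fluorobenzyl)oxy]-1,1'-binaphthalen-2-ol·SnCl4 (1.1 equiv, enantiomer giving 5R,10R), toluene, −78 → −60 °C, 48 h; aq NaHCO3; AgNO3–SiO2 chromatography to remove the 4(15)- and 4(5)-ene isomers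
Reagents that add atoms: none
Why: Proposed new method: the tin-activated chiral binaphthol (a Lewis-acid-assisted Brønsted acid) protonates C1 of the strained 1(10)-alkene on one enantiotopic face of the interconverting planar-chiral conformers, the 4,5-alkene attacks C10 through the chair–chair transition state to give the trans-fused eudesm-4-yl cation (C5 and C10 set together as 5α-H/10β-CH3, absolute sense from the acid), and loss of the axial 3α-proton gives the endocyclic alkene; the closest known reactions are enantioselective proton-initiated polyene cyclisations with such acids and the achiral acid-induced transannular cyclisation of germacrone to eudesmadienones.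

Step 2
Reactants: 2 (5R,10R)-eudesma-3,7(11)-dien-8-one
Product: 3 (3R,4S,5R,10R)-3α,4α-epoxyeudesm-7(11)-en-8-one
Conditions: mCPBA (1.1 equiv), NaHCO3, CH2Cl2, 0 °C
Reagents that add atoms: mCPBA, OOC(=O)c1cccc(Cl)c1
Why: Prilezhaev epoxidation, in which the electron-rich trisubstituted 3,4-alkene reacts far faster than the electron-poor tetrasubstituted enone and the peracid approaches the α-face anti to the axial C10 methyl group, setting C3 (R) and C4 (S).

Step 3
Reactants: 3 (3R,4S,5R,10R)-3α,4α-epoxyeudesm-7(11)-en-8-one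
Product: 4 (3R,4R,5R)-3α-hydroxyeremophila-7(11),9-dien-8-one
Conditions: (CF3SO2)2NH (5 mol %), (CF3)2CHOH/CH2Cl2 (1:4), −40 → 0 °C; Et3N quench
Reagents that add atoms: none
Why: Epoxide-initiated Wagner–Meerwein cascade (Westphalen-type backbone rearrangement, the eudesmane-to-eremophilane step of the biosynthesis), in which ionisation at tertiary C4 leaves the 3α-oxygen in place, the axial 5α-H migrates suprafacially to the α-face of C4 (giving 4β-CH3), the axial 10β-CH3 then migrates to the β-face of C5, and loss of H9 from the C10 cation gives the conjugated dienone as the thermodynamic sink, while the competing Meinwald hydride shift is disfavoured because H3 is equatorial and nearly orthogonal to the empty orbital at C4.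

Step 4
Reactants: 4 (3R,4R,5R)-3α-hydroxyeremophila-7(11),9-dien-8-one
Product: 6 (3R,4R,5S,10S)-3α-hydroxy-10αH-eremophil-7(11)-en-8-one, via dilithium alkoxide dienolate 5 (not isolated)
Conditions: Li (2.2 equiv), NH3(l)/THF, −78 °C, 20 min; solid NH4Cl
Reagents that add atoms: none
Why: Dissolving-metal (Birch-type) conjugate reduction, in which the planar s-trans ring enone takes up the electrons, axial protonation of the β-carbanion at C10 anti to the angular methyl group gives the trans-decalin (10α-H), and the resulting cross-conjugated dienolate resists further reduction and is protonated at C9 on quench to return the 7(11)-en-8-one.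

Step 5
Reactants: 7 3-methylfuran-2(5H)-one
Product: 8 potassium (Z)-4-hydroxy-2-methylbut-2-enoate
Conditions: KOH (1.00 equiv), H2O/THF, 0 °C → rt; evaporate; dry by toluene azeotrope
Reagents that add atoms: potassium hydroxide, [K+].[OH-]
Why: Lactone saponification, in which hydroxide opens the butenolide, the former ring fixes the Z geometry of the hydroxy-enoate, and the product is stable towards relactonisation as its carboxylate salt.

Step 6
Reactants: 8 potassium (Z)-4-hydroxy-2-methylbut-2-enoate; 9 angelic anhydride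
Product: 11 (Z)-2-methyl-4-{[(Z)-2-methylbut-2-enoyl]oxy}but-2-enoic acid, via dipotassium alkoxide carboxylate 10 (not isolated)
Conditions: KN(SiMe3)2 (1.05 equiv), 18-crown-6, THF, −78 °C; then 9 (1.1 equiv), −78 → −20 °C; cold 1 M HCl
Reagents that add atoms: none
Why: Alkoxide acylation by an anhydride without a nucleophilic catalyst, in which the potassium alkoxide is far more nucleophilic than the carboxylate, the carboxylate end cannot lactonise, and the angeloyl group is transferred without Z-to-E isomerisation.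

Step 7
Reactants: 11 (Z)-2-methyl-4-{[(Z)-2-methylbut-2-enoyl]oxy}but-2-enoic acid; 6 (3R,4R,5S,10S)-3α-hydroxy-10αH-eremophil-7(11)-en-8-one
Product: 13 (3R,4R,5S,10S)-3α-{(Z)-2-methyl-4-[(Z)-2-methylbut-2-enoyloxy]but-2-enoyloxy}-10αH-eremophil-7(11)-en-8-one, via mixed anhydride 12 (not isolated)
Conditions: 11 (1.5 equiv), 2,4,6-trichlorobenzoyl chloride, Et3N, toluene, 0 °C → rt; then 6, toluene, 75 °C
Reagents that add atoms: none
Why: Yamaguchi esterification, in which the single hydroxyl group attacks the less hindered enoyl carbonyl of the mixed anhydride, C3 keeps its configuration because its C–O bond is untouched, and leaving out a nucleophilic catalyst avoids Z-to-E isomerisation of the two angelate-type double bonds.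

Step 8
Reactants: 13 (3R,4R,5S,10S)-3α-{(Z)-2-methyl-4-[(Z)-2-methylbut-2-enoyloxy]but-2-enoyloxy}-10αH-eremophil-7(11)-en-8-one
Product: 15 CNP0308665.1, via potassium enolate 14 (not isolated)
Conditions: KN(SiMe3)2 (1.1 equiv), THF, −78 °C, 30 min; 2-(phenylsulfonyl)-3-phenyloxaziridine (1.5 equiv), −78 °C; aq NH4Cl
Reagents that add atoms: 2-(phenylsulfonyl)-3-phenyloxaziridine, O=S(=O)(c1ccccc1)N1OC1c1ccccc1
Why: Davis enolate hydroxylation, in which kinetic deprotonation takes place at the only α'-CH2 of the ketone (C9), far more acidic than the γ-hydrogens of the two enoates, and the oxaziridine attacks the enolate from the α-face away from the 1,3-related axial C5 methyl group to give the equatorial 9α-alcohol (9S), which is also the more stable epimer.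

## Compound list

1 | germacrone, (3E,7E)-3,7-dimethyl-10-(propan-2-ylidene)cyclodeca-3,7-dien-1-one | O=C1C/C(C)=C/CC/C(C)=C/CC1=C(C)C | starting material
2 | (5R,10R)-eudesma-3,7(11)-dien-8-one (trans-fused, 5α-H, 10β-CH3) | CC1=CCC[C@]2(C)CC(=O)C(=C(C)C)C[C@@H]12 | intermediate
3 | (3R,4S,5R,10R)-3α,4α-epoxyeudesm-7(11)-en-8-one | C[C@@]12O[C@@H]1CC[C@]3(C)CC(=O)C(=C(C)C)C[C@@H]23 | intermediate
4 | (3R,4R,5R)-3α-hydroxyeremophila-7(11),9-dien-8-one (4β,5β-dimethyl) | O[C@@H]1CCC2=CC(=O)C(=C(C)C)C[C@]2(C)[C@H]1C | intermediate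
5 | dilithium (3R,4R,5S,10S)-10αH-eremophila-7(11),8-diene-3α,8-diolate | [Li+].[Li+].[O-][C@@H]1CC[C@H]2C=C([O-])C(=C(C)C)C[C@]2(C)[C@H]1C | intermediate
6 | (3R,4R,5S,10S)-3α-hydroxy-10αH-eremophil-7(11)-en-8-one | O[C@@H]1CC[C@H]2CC(=O)C(=C(C)C)C[C@]2(C)[C@H]1C | intermediate
7 | 3-methylfuran-2(5H)-one | CC1=CCOC1=O | starting material
8 | potassium (Z)-4-hydroxy-2-methylbut-2-enoate | OC/C=C(/C)C(=O)[O-].[K+] | intermediate
9 | angelic anhydride, (Z)-2-methylbut-2-enoic anhydride | C/C=C(/C)C(=O)OC(=O)C(/C)=C\C | starting material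
10 | dipotassium (Z)-2-methyl-4-oxidobut-2-enoate | [K+].[K+].[O-]C/C=C(/C)C(=O)[O-] | intermediate
11 | (Z)-2-methyl-4-{[(Z)-2-methylbut-2-enoyl]oxy}but-2-enoic acid | C/C=C(/C)C(=O)OC/C=C(/C)C(=O)O | intermediate
12 | mixed anhydride of 11 with 2,4,6-trichlorobenzoic acid | C/C=C(/C)C(=O)OC/C=C(/C)C(=O)OC(=O)c1c(Cl)cc(Cl)cc1Cl | intermediate
13 | (3R,4R,5S,10S)-3α-{(Z)-2-methyl-4-[(Z)-2-methylbut-2-enoyloxy]but-2-enoyloxy}-10αH-eremophil-7(11)-en-8-one | C/C=C(/C)C(=O)OC/C=C(/C)C(=O)O[C@@H]1CC[C@H]2CC(=O)C(=C(C)C)C[C@]2(C)[C@H]1C | intermediate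
14 | potassium 8(9)-enolate of 13 | C/C=C(/C)C(=O)OC/C=C(/C)C(=O)O[C@@H]1CC[C@H]2C=C([O-])C(=C(C)C)C[C@]2(C)[C@H]1C.[K+] | intermediate
15 | CNP0308665.1, (3R,4R,5R,9S,10R)-3α-{(Z)-2-methyl-4-[(Z)-2-methylbut-2-enoyloxy]but-2-enoyloxy}-9α-hydroxy-10αH-eremophil-7(11)-en-8-one | C/C=C(/C)C(=O)OC/C=C(/C)C(=O)O[C@@H]1CC[C@H]2[C@H](O)C(=O)C(=C(C)C)C[C@]2(C)[C@H]1C | target

## Step count and risks

Total step count: 8. Longest linear sequence: 6 steps (steps 1, 2, 3, 4, 7, 8); the acid branch (steps 5, 6) joins at step 7.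

The three steps most likely to fail:

Step 1. The enantioselectivity of the protonation is unproven on a ketone-bearing ten-membered ring, and the cation can also lose a proton to give the 4(15)- or 4(5)-alkene. The fallback sets out from 1 and comes back at 4. Germacrone 1 is cyclised with an achiral acid (4-toluenesulfonic acid monohydrate, 10 mol %, CH2Cl2, 0 °C) to racemic eudesma-3,7(11)-dien-8-one F1. This is carried through the same epoxidation to racemic 3α,4α-epoxyeudesm-7(11)-en-8-one F2 and the same acid-triggered rearrangement to racemic 3α-hydroxyeremophila-7(11),9-dien-8-one F3. F3 is then resolved by preparative chromatography on a chiral stationary phase (amylose tris(3,5-dimethylphenylcarbamate), supercritical CO2/MeOH), and the (3R,4R,5R)-enantiomer is compound 4.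

Step 3. The C4 cation may instead give the 3-ketone (Meinwald shift), a ring-contracted aldehyde or allylic alcohols. The fallback sets out from 2 and comes back at 4. Diene 2 is dihydroxylated from the α-face (OsO4 2 mol %, N-methylmorpholine N-oxide, acetone/H2O) to (3R,4S,5R,10R)-3α,4α-dihydroxyeudesm-7(11)-en-8-one F4. Only the secondary hydroxyl is acetylated (Ac2O, pyridine, 4-(dimethylamino)pyridine 5 mol %) to give (3R,4S,5R,10R)-3α-acetoxy-4α-hydroxyeudesm-7(11)-en-8-one F5. Classical Westphalen conditions (H2SO4 cat., Ac2O/AcOH, 0 °C) then ionise the tertiary alcohol. The neighbouring acetoxy group cannot undergo the pinacol shift, so the same hydride and methyl shifts follow and give (3R,4R,5R)-3α-acetoxyeremophila-7(11),9-dien-8-one F6. Methanolysis (K2CO3, MeOH, rt) gives 4.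

Step 4. Both β-carbons of the cross-conjugated dienone are fully substituted, so lithium may reduce the isopropylidene double bond instead of the 9,10-double bond. The fallback sets out from 4 and comes back at 6 and makes no new compound (F0). It replaces electron transfer by a homogeneous hydrogenation that saturates only the s-trans ring C=C of cross-conjugated dienones, as in the piperitenone-to-pulegone case. Conditions: H2 (50 atm), [NH2Me2][{RuCl(BINAP)}2(μ-Cl)3] (1 mol %; BINAP = 2,2'-bis(diphenylphosphino)-1,1'-binaphthyl, the enantiomer matched to α-face delivery at C10), MeOH, 40 °C. The tetrasubstituted s-cis isopropylidene enone is left intact.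

## Further compounds

F1 | step 1 | racemic eudesma-3,7(11)-dien-8-one (2 and its enantiomer, 1:1) | CC1=CCC[C@]2(C)CC(=O)C(=C(C)C)C[C@@H]12.CC1=CCC[C@@]2(C)CC(=O)C(=C(C)C)C[C@H]12
F2 | step 1 | racemic 3α,4α-epoxyeudesm-7(11)-en-8-one (3 and its enantiomer, 1:1) | C[C@@]12O[C@@H]1CC[C@]3(C)CC(=O)C(=C(C)C)C[C@@H]23.C[C@]12O[C@H]1CC[C@@]3(C)CC(=O)C(=C(C)C)C[C@H]23
F3 | step 1 | racemic 3α-hydroxyeremophila-7(11),9-dien-8-one (4 and its enantiomer, 1:1) | O[C@@H]1CCC2=CC(=O)C(=C(C)C)C[C@]2(C)[C@H]1C.O[C@H]1CCC2=CC(=O)C(=C(C)C)C[C@@]2(C)[C@@H]1C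
F4 | step 3 | (3R,4S,5R,10R)-3α,4α-dihydroxyeudesm-7(11)-en-8-one | C[C@@]1(O)[C@H](O)CC[C@]2(C)CC(=O)C(=C(C)C)C[C@@H]12
F5 | step 3 | (3R,4S,5R,10R)-3α-acetoxy-4α-hydroxyeudesm-7(11)-en-8-one | C[C@@]1(O)[C@H](OC(C)=O)CC[C@]2(C)CC(=O)C(=C(C)C)C[C@@H]12
F6 | step 3 | (3R,4R,5R)-3α-acetoxyeremophila-7(11),9-dien-8-one | CC(=O)O[C@@H]1CCC2=CC(=O)C(=C(C)C)C[C@]2(C)[C@H]1C
F0 | step 4 | none | none
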